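## Retrosynthetic overview

1. Target ⇐ anti bromochlorination of the ring‑B trisubstituted olefin of a deschloro‑elatol‑type acetate (10).
2. Ring‑A cis‑bromohydrin acetate ⇐ regiodefined silyl enol ether 8 (bromination, then equatorial hydride delivery and acetylation).
3. Spiro stereocentre ⇐ enantioselective deprotonation of the Cs‑symmetric spiro‑ketone 6 (symmetry‑breaking), then methylation of the enol triflate.
4. 6 ⇐ spiro‑dienone 4 by vinylogous deconjugation (exocyclic methylene) and conjugate methylation (gem‑dimethyl).
5. 4 ⇐ dearomative [4+2] of a transient p‑quinone methide with a 2‑silyloxybutadiene. Ring A is the former arene; ring B is formed in the cycloaddition.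

Assumptions: the target is the (2R,3S,6R,8S,9S) isomer encoded by the SMILES. Diene 3 and (S,S)‑bis(1‑phenylethyl)amine are bought (3 is otherwise one step from methyl vinyl ketone).

Numbering used throughout (spiro[5.5]undecane): C1 = CMe2, C2 = CHBr, C3 = CHOAc, C4 = CH2, C5 = C(=CH2), C6 = spiro, C7 = CH2, C8 = CHCl, C9 = C(Me)Br, C10 and C11 = CH2.

## Route

**Step 1**
Reactants: 1, 4‑hydroxy‑2,6‑dimethylbenzaldehyde
Product: 2, 4‑[(dimethylamino)methyl]‑3,5‑dimethylphenol
Conditions: Me2NH (2 M in THF), NaBH(OAc)3, AcOH, DCE, rt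
Reagents that add atoms: dimethylamine, CNC
Why: Reductive amination gives the phenolic Mannich base, a storable precursor of the p‑quinone methide.

**Step 2**
Reactants: 2; 3, 2‑(tert‑butyldimethylsilyloxy)buta‑1,3‑diene (4 equiv)
Product: 4, 9‑(tert‑butyldimethylsilyloxy)‑1,5‑dimethylspiro[5.5]undeca‑1,4,8‑trien‑3‑one (achiral)
Conditions: MeI (1.05 equiv), MeCN, rt, evaporate; then 3, i‑Pr2NEt (slow addition), MeCN, 60 °C
Reagents that add atoms: none (all non‑hydrogen atoms come from 2 and 3; NMe3 is lost)
Why: Proposed new method: quaternisation and base‑triggered 1,6‑elimination of NMe3 release the transient 3,5‑dimethyl p‑quinone methide, whose electron‑poor exocyclic C=C should take up the silyloxydiene in a dearomative, probably asynchronous Diels–Alder reaction (nucleophilic diene CH2 onto the exocyclic CH2, ring closure at the ipso carbon because both ortho positions carry methyl), giving the spiro centre and ring B in one step; the closest known reactions are the 1,6‑addition/ipso‑closure [2+1] and [3+2] spiro‑annulations of p‑quinone methides and Diels–Alder reactions of α‑methylene ketones.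

**Step 3**
Reactants: 4
Product: 5, (±)‑9‑(tert‑butyldimethylsilyloxy)‑1‑methyl‑5‑methylidenespiro[5.5]undeca‑1,8‑dien‑3‑one
Conditions: KHMDS (1.05 equiv), THF, −78 °C; AcOH (1.2 equiv), −78 °C
Reagents that add atoms: none
Why: With no α‑hydrogens available, the base removes a γ‑methyl proton to give the cross‑conjugated trienolate, and kinetic α‑protonation (deconjugation of the Ringold type) installs the exocyclic methylene on one arm; the product is racemic, and its stereocentre is erased in step 4.

**Step 4**
Reactants: 5
Product: 6, 1,1‑dimethyl‑5‑methylidene‑3‑(triisopropylsilyloxy)spiro[5.5]undec‑2‑en‑9‑one (achiral, Cs)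
Conditions: Me2CuLi (3 equiv), Et2O/THF, −40 → 0 °C; TIPSOTf, Et3N, −78 → 0 °C; then K2CO3, MeOH/THF, 0 °C → rt on the crude product
Reagents that add atoms: lithium dimethylcuprate, [Li+].C[Cu-]C; triisopropylsilyl triflate, CC(C)[Si](C(C)C)(C(C)C)OS(=O)(=O)C(F)(F)F
Why: Gilman conjugate addition to the remaining β‑methyl enone builds the gem‑dimethyl carbon, O‑silylation fixes the enolate regiochemistry towards C2, and selective methanolysis of the unhindered TBS enol ether (the TIPS enol ether next to the quaternary carbon is far slower) unmasks the ring‑B ketone, so the molecule has a mirror plane and no stereocentre.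

**Step 5**
Reactants: 6
Product: 7, (6R)‑1,1‑dimethyl‑5‑methylidene‑3‑(triisopropylsilyloxy)spiro[5.5]undeca‑2,8‑dien‑9‑yl trifluoromethanesulfonate
Conditions: (S,S)‑[PhCH(Me)]2NH·HCl, n‑BuLi (2 equiv), THF, −78 °C; 6, −78 °C; Comins' reagent, −78 → −20 °C
Reagents that add atoms: N‑(5‑chloro‑2‑pyridyl)bis(trifluoromethanesulfonimide), FC(F)(F)S(=O)(=O)N(c1ccc(Cl)cn1)S(=O)(=O)C(F)(F)F
Why: Simpkins–Koga asymmetric deprotonation removes one of the two enantiotopic axial α‑protons of the chair‑locked ketone (C1 equatorial, C5 axial), and triflation fixes the olefin position that defines C6 as R (expected 85–95% ee, to be upgraded by crystallisation of 9 or 10); the (S,S)‑amide is chosen by analogy with 4‑tert‑butylcyclohexanone, where the (R,R)‑amide gives the (S)‑enol derivative, and the antipodal amine is available if the sense proves opposite.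

**Step 6**
Reactants: 7
Product: 8, (6R)‑1,1,9‑trimethyl‑5‑methylidene‑3‑(triisopropylsilyloxy)spiro[5.5]undeca‑2,8‑diene
Conditions: MeMgBr, Fe(acac)3 (5 mol%), THF/NMP, −30 °C
Reagents that add atoms: methylmagnesium bromide, C[Mg]Br
Why: Iron‑catalysed Kumada (Fürstner) coupling of the alkenyl triflate installs the C9 methyl without touching the silyl enol ether or the exocyclic alkene, and C6 is unaffected.

**Step 7**
Reactants: 8
Product: 9, (2R,6R)‑2‑bromo‑1,1,9‑trimethyl‑5‑methylidenespiro[5.5]undec‑8‑en‑3‑one
Conditions: NBS (1.05 equiv), NaHCO3, THF, −78 → −20 °C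
Reagents that add atoms: N‑bromosuccinimide, O=C1CCC(=O)N1Br
Why: Electrophilic bromination of the silyl enol ether is regiospecific at C2, and Br+ should enter anti to the pseudo‑axial C11 methylene (a 1,3‑diaxial block, like C19 in 3‑keto‑steroids) to give the equatorial bromide cis to C7, the elatol‑type relative configuration; the C2 epimers are separable, and the minor one can be recycled by acid‑catalysed equilibration.

**Step 8**
Reactants: 9
Product: 10, (2R,3S,6R)‑2‑bromo‑1,1,9‑trimethyl‑5‑methylidenespiro[5.5]undec‑8‑en‑3‑yl acetate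
Conditions: DIBAL, CH2Cl2, −78 °C; then pyridine, DMAP, Ac2O, −78 → 0 °C
Reagents that add atoms: acetic anhydride, CC(=O)OC(C)=O
Why: The axial trajectory is blocked by the syn‑axial C1 methyl, so the bulky hydride attacks equatorially to give the axial alkoxide cis to the equatorial bromide (C3 S), which is trapped in the same pot as the acetate (reductive acetylation); a cis‑bromohydrin cannot close to an epoxide.

**Step 9**
Reactants: 10
Product: 11, 9‑acetylisoobtusol, (2R,3S,6R,8S,9S)‑2,9‑dibromo‑8‑chloro‑1,1,9‑trimethyl‑5‑methylidenespiro[5.5]undecan‑3‑yl acetate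
Conditions: n‑Bu4N+ BrCl2− (1.0 equiv), CH2Cl2, −40 → 0 °C, dark, cold work‑up
Reagents that add atoms: tetrabutylammonium dichlorobromate (the Bu4NCl·BrCl salt, written as its ion pair), CCCC[N+](CCCC)(CCCC)CCCC.[Cl-].ClBr
Why: In this anti bromochlorination under Fürst–Plattner control, Br+ should add to the ring‑B face anti to the axial C5 substituent (C1 equatorial) and chloride should open the bridged intermediate trans‑diaxially at secondary C8, as in 5α‑bromo‑6β‑chloro steroid formation from Δ5‑olefins. The trihalide anion reinforces this regiochemistry, since it reacts through a weakly bridged, nucleophile‑assisted transition state that sends chloride to the less hindered carbon. This places Br on C9 cis to C1 and Cl on C8 cis to C5, with the trisubstituted olefin reacting ahead of the hindered exocyclic alkene.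

## Compound list

1 | 4‑hydroxy‑2,6‑dimethylbenzaldehyde | Cc1cc(O)cc(C)c1C=O | starting material
2 | 4‑[(dimethylamino)methyl]‑3,5‑dimethylphenol | CN(C)Cc1c(C)cc(O)cc1C | intermediate
3 | 2‑(tert‑butyldimethylsilyloxy)buta‑1,3‑diene | C=CC(=C)O[Si](C)(C)C(C)(C)C | starting material
4 | 9‑(TBSO)‑1,5‑dimethylspiro[5.5]undeca‑1,4,8‑trien‑3‑one | CC1=CC(=O)C=C(C)C12CCC(O[Si](C)(C)C(C)(C)C)=CC2 | intermediate
5 | (±)‑9‑(TBSO)‑1‑methyl‑5‑methylidenespiro[5.5]undeca‑1,8‑dien‑3‑one | C=C1CC(=O)C=C(C)C12CCC(O[Si](C)(C)C(C)(C)C)=CC2 | intermediate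
6 | 1,1‑dimethyl‑5‑methylidene‑3‑(TIPSO)spiro[5.5]undec‑2‑en‑9‑one | C=C1CC(O[Si](C(C)C)(C(C)C)C(C)C)=CC(C)(C)C12CCC(=O)CC2 | intermediate
7 | (6R)‑1,1‑dimethyl‑5‑methylidene‑3‑(TIPSO)spiro[5.5]undeca‑2,8‑dien‑9‑yl triflate | C=C1CC(O[Si](C(C)C)(C(C)C)C(C)C)=CC(C)(C)[C@@]12CCC(OS(=O)(=O)C(F)(F)F)=CC2 | intermediate
8 | (6R)‑1,1,9‑trimethyl‑5‑methylidene‑3‑(TIPSO)spiro[5.5]undeca‑2,8‑diene | C=C1CC(O[Si](C(C)C)(C(C)C)C(C)C)=CC(C)(C)[C@@]12CCC(C)=CC2 | intermediate
9 | (2R,6R)‑2‑bromo‑1,1,9‑trimethyl‑5‑methylidenespiro[5.5]undec‑8‑en‑3‑one | C=C1CC(=O)[C@H](Br)C(C)(C)[C@@]12CCC(C)=CC2 | intermediate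
10 | (2R,3S,6R)‑2‑bromo‑1,1,9‑trimethyl‑5‑methylidenespiro[5.5]undec‑8‑en‑3‑yl acetate | C=C1C[C@H](OC(C)=O)[C@H](Br)C(C)(C)[C@@]12CCC(C)=CC2 | intermediate
11 | 9‑acetylisoobtusol | C=C1C[C@H](OC(C)=O)[C@H](Br)C(C)(C)[C@@]12CC[C@](C)(Br)[C@@H](Cl)C2 | target

## Step count and risks

Total steps: 9. Longest linear sequence: 9.

Steps most likely to fail, each with a fallback that changes the approach:

- **Step 2 (quinone‑methide Diels–Alder).** The quinone methide may oligomerise, or the reaction may stop at the 1,6‑adduct. Fallback: build the same spiro‑dienone by intramolecular phenoxide ipso‑alkylation (Winstein–Masamune). The para side chain ArCH2CH2C(OCH2CH2O)CH2CH2OTs is made from 4‑bromo‑3,5‑dimethylphenol and closed with t‑BuOK; the ketal then replaces the TBS enol ether in steps 3–4.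
- **Step 4 (conjugate methylation next to the spiro quaternary carbon).** The β‑carbon is very hindered and the substrate is enolisable. Fallback: Luche reduction of the enone in 5, hydroxyl‑directed Simmons–Smith cyclopropanation, reoxidation, then Li/NH3 reductive opening of the cyclopropyl ketone. This gives the gem‑dimethyl group and the same regiodefined enolate for TIPS trapping.
- **Step 9 (regio‑ and facial selectivity of the bromochlorination).** Markovnikov opening would give the obtusol‑type isomer with Cl on the tertiary carbon. Fallback: epoxidise 10 with mCPBA on the same face, open trans‑diaxially at C8 with LiCl/AcOH, then replace the tertiary C9–OH by bromide with retention through the neighbouring‑chlorine (chloronium) pathway (TMSBr, CH2Cl2, low temperature).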